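The cyclohexane ring is cut at C2–C3 and C4–C5 (ring: C1 methyl-bearing epoxide carbon, C2 epoxide CH, C3 CH2, C4 side-chain CH, C5 CHOAc, C6 CHOAng; side chain C7–C11). The key step, a type 2 intramolecular Diels–Alder reaction through a diisopropylsilyl tether from the C6 enol oxygen to the C8 hydroxyl, forms both bonds, the ring and the C4 and C5 stereocenters at once. It exploits the 1,3 relationship of the C6 oxygen to C4 and the cis C4/C5 pair: the tether overrides the para preference of the siloxy diene, forces the endo mode and relays C8. The precursor is an acyclic silaketal of an acetoxy dienol and an α'-hydroxy vinyl ketone.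

Key step: step 5

Remark: the locants C1–C11 defined above are used for all intermediates; the (Z) geometry of the enol silyl ether and the exo placement of the C8 side chain in the cycloaddition are expectations from analogy and a rough transition-state model, not established facts.

Step 1
Reactants: 1 methyl (S)-oxirane-2-carboxylate; 2 2-methylprop-1-enylmagnesium bromide
Product: 3 methyl (S)-2-hydroxy-5-methylhex-4-enoate
Conditions: CuI (10 mol%), THF, −40 °C; aq. NH4Cl
Reagents that add atoms: none
Why: Copper-catalysed Grignard opening of the epoxide at its unsubstituted carbon (SN2) should leave the ester and the existing stereocenter untouched, so the (S) carbinol that becomes C8 is taken from the chiral pool.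

Step 2
Reactants: 3 methyl (S)-2-hydroxy-5-methylhex-4-enoate
Product: 5 (S)-4-hydroxy-7-methylocta-1,6-dien-3-one, via Weinreb amide 4 (not isolated)
Conditions: MeNH(OMe)·HCl, iPrMgCl, THF, −20 °C; then CH2=CHMgBr, 0 °C; inverse quench into cold 1 M HCl
Reagents that add atoms: vinylmagnesium bromide, C=C[Mg]Br
Why: One-pot Weinreb ketone synthesis: the magnesium amide of N,O-dimethylhydroxylamine should convert the ester into amide 4, whose chelated adduct with the vinyl Grignard reagent collapses to the vinyl ketone only on acidic quench, and the alkoxide-bearing C8 is not expected to enolise.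

Step 3
Reactants: 6 acetoxyacetyl chloride; 7 tributyl(prop-1-en-2-yl)stannane
Product: 8 3-methyl-2-oxobut-3-en-1-yl acetate
Conditions: PdCl(CH2Ph)(PPh3)2 (2 mol%), BHT, CHCl3, 60 °C
Reagents that add atoms: none
Why: Stille acyl coupling (oxidative addition of the acid chloride, transfer of the isopropenyl group from tin, reductive elimination) should give the α-methylene ketone without touching the acetate.

Step 4
Reactants: 8 3-methyl-2-oxobut-3-en-1-yl acetate; 5 (S)-4-hydroxy-7-methylocta-1,6-dien-3-one
Product: 10 mixed diisopropylsilaketal of the (Z)-dienol of 8 and alcohol 5, via enol silyl triflate 9 (not isolated)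
Conditions: iPr2Si(OTf)2 (1.0 equiv), Et3N, CH2Cl2, −78 to 0 °C; then 5, 2,6-lutidine, −78 to 0 °C
Reagents that add atoms: diisopropylsilyl bis(trifluoromethanesulfonate), CC(C)[Si](OS(=O)(=O)C(F)(F)F)(OS(=O)(=O)C(F)(F)F)C(C)C
Why: Soft enolisation of the α-acetoxy ketone, which has only one enolisable side, should give the (Z) enol silyl triflate 9 (acetoxy and siloxy cis, as is usual for α-oxygenated ketones), and its remaining Si–OTf bond is then displaced by the secondary hydroxyl of 5 in a sequential silicon-tether formation.

Step 5
Reactants: 10 mixed diisopropylsilaketal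
Product: 11 bridged cycloadduct 11-acetoxy-3,3-diisopropyl-10-methyl-5-(3-methylbut-2-enyl)-2,4-dioxa-3-silabicyclo[5.3.1]undec-1(10)-en-6-one
Conditions: toluene (0.005 M), BHT, 2,6-di-tert-butylpyridine (cat.), 130 °C, sealed tube
Reagents that add atoms: none
Why: On heating, the electron-rich 1-acetoxy-2-siloxy diene (C5=C6–C1=C2) and the tethered vinyl ketone (C3=C4, activated by the C7 carbonyl) should combine in a concerted, asynchronous [4+2] cycloaddition that forms C2–C3 and C4–C5 together; the closest known reaction type is the type 2 intramolecular Diels–Alder reaction of 2-substituted dienes run through a disposable silyl acetal tether. The cyclohexene ring closes by the cycloaddition itself, and the eight-membered silaketal ring closes with it in the bridged 1,3 mode to give a bicyclo[5.3.1] bridgehead enol ether. C5 is set by the (Z) geometry of the enol acetate (acetoxy on the outside of the s-cis diene) and C4 by the tether, which can span C6 and C4 only if the C7 carbonyl lies endo, so the C5 acetoxy and the C4 acyl group must end up cis. The diene face is chosen by C8: in the bridged transition state the CH2 of the prenyl chain is expected to sit exo on the forming eight-membered ring, anti to the diisopropylsilyl group, which for (8S) corresponds to the ring configuration of the target. The step needs 1,3 regiochemistry against the electronic para preference of a 2-siloxy diene and intramolecular over bimolecular reaction; the five-atom tether should secure the first and high dilution the second.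

Step 6
Reactants: 11 bridged cycloadduct
Product: 12 methylidene cycloadduct 3,3-diisopropyl-10-methyl-5-(3-methylbut-2-enyl)-6-methylidene-2,4-dioxa-3-silabicyclo[5.3.1]undec-1(10)-en-11-yl acetate
Conditions: Tebbe reagent Cp2Ti(μ-Cl)(μ-CH2)AlMe2 (1.2 equiv), pyridine, THF/toluene, −40 to 0 °C
Reagents that add atoms: Tebbe reagent, C[Al-]1(C)C[Ti]([Cl+]1)(C2C=CC=C2)C3C=CC=C3
Why: Tebbe methylenation: the titanium methylidene reacts with ketones well below the temperature at which it attacks esters and is not basic, so the hindered C7 ketone should be converted without epimerising C4, eliminating the β-acetoxy group or touching the acetate and silyl enol ether.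

Step 7
Reactants: 12 methylidene cycloadduct
Product: 14 6-[(3S)-3-hydroxy-6-methylhepta-1,5-dien-2-yl]-3-methyl-2-oxocyclohex-3-en-1-yl acetate (1,6-cis), via acetoxysilyl ether 13 (not isolated)
Conditions: Pd(OAc)2 (1.1 equiv), MeCN, rt; then HF·pyridine, THF, 0 °C
Reagents that add atoms: none
Why: Saegusa–Ito oxidation: Pd(OAc)2 should attack C1 of the silyl enol ether with loss of silicon as the acetoxysilane 13, β-hydride elimination towards ring C2 then gives the conjugated C1=C2 enone at the position fixed by the cycloaddition, and HF·pyridine cleaves the remaining C8–O–Si bond.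

Step 8
Reactants: 14 hydroxy enone; 15 angelic acid [(Z)-2-methylbut-2-enoic acid]
Product: 16 C8 angelate of enone 14
Conditions: 15, 2,4,6-trichlorobenzoyl chloride, Et3N, toluene, rt; then 14, 60 °C
Reagents that add atoms: none
Why: Yamaguchi esterification through the mixed 2,4,6-trichlorobenzoic anhydride should acylate the unhindered allylic C8 hydroxyl with retention at C8 under conditions chosen to keep the (Z) geometry of the angelate.

Step 9
Reactants: 16 C8 angelate of enone 14
Product: 17 all-cis allylic alcohol (C6 hydroxyl cis to the C5 acetoxy group and the C4 side chain)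
Conditions: NaBH4, CeCl3·7H2O, MeOH, −78 °C; AcOH quench
Reagents that add atoms: none
Why: Luche 1,2-reduction: hydride should add to the C6 carbonyl from the face opposite the cis C5 acetoxy and C4 substituents, which sets C6 with its oxygen cis to both, while the esters are not reduced at this temperature.

Step 10
Reactants: 17 all-cis allylic alcohol
Product: 18 epoxy alcohol (C1–C2 epoxide cis to the C6 hydroxyl)
Conditions: VO(acac)2 (5 mol%), t-BuOOH, CH2Cl2, 0 °C to rt
Reagents that add atoms: tert-butyl hydroperoxide, CC(C)(C)OO
Why: Vanadium-catalysed hydroxyl-directed epoxidation: the C6 hydroxyl should deliver oxygen to its own face of the C1=C2 bond, which sets C1 and C2, and the prenyl alkene and the acylated allylic alkene lack a directing hydroxyl and are left alone.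

Step 11
Reactants: 18 epoxy alcohol; 15 angelic acid
Product: 19 C6,C8 bis-angelate with the prenyl side chain still an alkene
Conditions: 15, 2,4,6-trichlorobenzoyl chloride, Et3N, toluene, rt; then 18, 80 °C
Reagents that add atoms: none
Why: A second Yamaguchi esterification should acylate the hindered C6 hydroxyl with retention; the cis epoxy alcohol cannot undergo Payne rearrangement because its alkoxide cannot reach the backside of C1.

Step 12
Reactants: 19 bis-angelate
Product: 20 CNP0118696.1
Conditions: ent-Shi ketone (1,2:4,5-di-O-isopropylidene-β-L-erythro-2,3-hexodiulo-2,6-pyranose, 0.3 equiv), KHSO5 (as Oxone), K2CO3, Bu4NHSO4, MeCN/CH2(OMe)2/aq. Na2B4O7–Na2EDTA buffer, 0 °C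
Reagents that add atoms: potassium peroxymonosulfate, [K+].[O-]S(=O)(=O)OO
Why: Shi asymmetric epoxidation: the chiral dioxirane formed from the L-series ketone should epoxidise the only electron-rich trisubstituted alkene and fix (S) at C10 by catalyst control, while the 1,1-disubstituted alkene and the two conjugated angelate alkenes react far more slowly.

Compound list
1 | methyl (S)-oxirane-2-carboxylate (methyl (S)-glycidate) | COC(=O)[C@@H]1CO1 | starting material
2 | 2-methylprop-1-enylmagnesium bromide | CC(C)=C[Mg]Br | starting material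
3 | methyl (S)-2-hydroxy-5-methylhex-4-enoate | COC(=O)[C@@H](O)CC=C(C)C | intermediate
4 | (S)-2-hydroxy-N-methoxy-N,5-dimethylhex-4-enamide (Weinreb amide, not isolated) | CON(C)C(=O)[C@@H](O)CC=C(C)C | intermediate
5 | (S)-4-hydroxy-7-methylocta-1,6-dien-3-one | C=CC(=O)[C@@H](O)CC=C(C)C | intermediate
6 | acetoxyacetyl chloride | CC(=O)OCC(Cl)=O | starting material
7 | tributyl(prop-1-en-2-yl)stannane | CCCC[Sn](CCCC)(CCCC)C(C)=C | starting material
8 | 3-methyl-2-oxobut-3-en-1-yl acetate | CC(=O)OCC(=O)C(C)=C | intermediate
9 | (Z)-2-[diisopropyl(trifluoromethylsulfonyloxy)silyloxy]-3-methylbuta-1,3-dien-1-yl acetate (enol silyl triflate, not isolated) | CC(=O)O/C=C(\O[Si](C(C)C)(C(C)C)OS(=O)(=O)C(F)(F)F)C(C)=C | intermediate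
10 | mixed diisopropylsilaketal: (Z)-2-{diisopropyl[(S)-7-methyl-3-oxoocta-1,6-dien-4-yloxy]silyloxy}-3-methylbuta-1,3-dien-1-yl acetate | C=CC(=O)[C@H](CC=C(C)C)O[Si](C(C)C)(C(C)C)O/C(=C\OC(C)=O)C(C)=C | intermediate
11 | bridged cycloadduct: 11-acetoxy-3,3-diisopropyl-10-methyl-5-(3-methylbut-2-enyl)-2,4-dioxa-3-silabicyclo[5.3.1]undec-1(10)-en-6-one, acetoxy group cis to the carbonyl-bearing bridge, C8 as in 5 | O=C1[C@H](CC=C(C)C)O[Si](C(C)C)(C(C)C)OC2=C(C)CC[C@@H]1[C@H]2OC(C)=O | intermediate
12 | methylidene cycloadduct: 6-methylidene analogue of 11 | C=C1[C@H](CC=C(C)C)O[Si](C(C)C)(C(C)C)OC2=C(C)CC[C@@H]1[C@H]2OC(C)=O | intermediate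
13 | acetoxy(diisopropyl)silyl ether of 14 at the C8 oxygen (not isolated) | C=C([C@H](CC=C(C)C)O[Si](OC(C)=O)(C(C)C)C(C)C)[C@@H]1CC=C(C)C(=O)[C@@H]1OC(C)=O | intermediate
14 | 6-[(3S)-3-hydroxy-6-methylhepta-1,5-dien-2-yl]-3-methyl-2-oxocyclohex-3-en-1-yl acetate, 1,6-cis (C4 side chain and C5 acetoxy cis) | C=C([C@H](CC=C(C)C)O)[C@@H]1CC=C(C)C(=O)[C@@H]1OC(C)=O | intermediate
15 | angelic acid, (Z)-2-methylbut-2-enoic acid | C/C=C(/C)C(O)=O | starting material
16 | C8 angelate of 14 | C=C([C@H](CC=C(C)C)OC(=O)/C(C)=C\C)[C@@H]1CC=C(C)C(=O)[C@@H]1OC(C)=O | intermediate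
17 | allylic alcohol: C6 hydroxyl, C5 acetoxy and C4 side chain all cis; C1=C2 alkene | C=C([C@H](CC=C(C)C)OC(=O)/C(C)=C\C)[C@@H]1CC=C(C)[C@H](O)[C@@H]1OC(C)=O | intermediate
18 | epoxy alcohol: C1–C2 epoxide cis to the C6 hydroxyl, otherwise as 17 | C=C([C@H](CC=C(C)C)OC(=O)/C(C)=C\C)[C@@H]1C[C@@H]2O[C@]2(C)[C@H](O)[C@@H]1OC(C)=O | intermediate
19 | C6,C8 bis-angelate of the ring epoxide with the C10=C11 alkene | C=C([C@H](CC=C(C)C)OC(=O)/C(C)=C\C)[C@@H]1C[C@@H]2O[C@]2(C)[C@H](OC(=O)/C(C)=C\C)[C@@H]1OC(C)=O | intermediate
20 | CNP0118696.1 | C=C([C@H](C[C@@H]1OC1(C)C)OC(=O)/C(C)=C\C)[C@@H]1C[C@@H]2O[C@]2(C)[C@H](OC(=O)/C(C)=C\C)[C@@H]1OC(C)=O | target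

Total step count: 12. Longest linear sequence: 11 steps (steps 1, 2, 4–12; step 3 is a one-step branch).

Steps most likely to fail

Step 5. The remote, conformationally mobile C8 substituent may discriminate the two diene faces poorly or in the opposite sense, and the electronically favoured bimolecular (para) cycloaddition may compete with the strained intramolecular mode. The fallback keeps the tethered cycloaddition but changes the stereochemical strategy from retention to inversion at C8; it sets out from Grignard reagent 2 and enone 8 and comes back at 16. Purchased methyl (R)-oxirane-2-carboxylate F1 would be opened with 2 as in step 1 to give methyl (R)-2-hydroxy-5-methylhex-4-enoate F2. The one-pot sequence of step 2 would convert it, through the (R)-Weinreb amide F3, into (R)-4-hydroxy-7-methylocta-1,6-dien-3-one F4. Silaketal formation with 9 (from 8) would give the C8-epimeric silaketal F5, whose cycloaddition would then place the ring on the required face and give the C8-epimeric cycloadduct F6. Tebbe methylenation would give the C8-epimeric methylidene cycloadduct F7, and Pd(OAc)2 followed by HF·pyridine would give, through the C8-epimeric acetoxysilyl ether F8, the (8R)-hydroxy enone F9. A Mitsunobu esterification of F9 with angelic acid 15 (PPh3, diisopropyl azodicarboxylate, toluene, 0 °C) would invert C8 and deliver 16.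

Step 7. Palladium may fail to engage the hindered bridgehead dialkoxysilyl enol ether, β-hydride elimination may run towards the C1 methyl group to give the exocyclic enone, or protodesilylation may return the saturated ketone. The fallback replaces the palladium dehydrogenation by selenium chemistry; it sets out from 12 and comes back at 14. PhSeCl (1.0 equiv, CH2Cl2, −78 °C) would react with the silyl enol ether at C1 to give the chlorosilyl ether of the α-phenylselanyl ketone F10. HF·pyridine would free the C8 hydroxyl to give the α-phenylselanyl hydroxy ketone F11 (either configuration at C1 is usable). H2O2 with pyridine (CH2Cl2, 0 °C) would then oxidise selenium and the selenoxide would undergo syn-elimination towards C2 to give 14.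

Step 11. Acylation of the hindered C6 hydroxyl may be so slow that the activated angelate isomerises to the tiglate or the neighbouring cis C5 acetate migrates to C6. The fallback builds the (Z) alkene after an easy acylation; it sets out from 18 and comes back at 19. The C6 hydroxyl would be esterified with the non-isomerisable 2-[bis(2,2,2-trifluoroethoxy)phosphoryl]propanoic acid (N,N'-diisopropylcarbodiimide, cat. DMAP, CH2Cl2, 0 °C) to give the C6 phosphonopropanoate F12 (mixture at the phosphonate α-carbon). A Still–Gennari olefination (KN(SiMe3)2, 18-crown-6, THF, −78 °C, then acetaldehyde) would form the (Z)-2-methylbut-2-enoate and give 19.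

Further compounds
F1 | step 5 | methyl (R)-oxirane-2-carboxylate (purchased) | COC(=O)[C@H]1CO1
F2 | step 5 | methyl (R)-2-hydroxy-5-methylhex-4-enoate | COC(=O)[C@H](O)CC=C(C)C
F3 | step 5 | (R)-2-hydroxy-N-methoxy-N,5-dimethylhex-4-enamide | CON(C)C(=O)[C@H](O)CC=C(C)C
F4 | step 5 | (R)-4-hydroxy-7-methylocta-1,6-dien-3-one | C=CC(=O)[C@H](O)CC=C(C)C
F5 | step 5 | C8-epimeric silaketal (epimer of 10) | C=CC(=O)[C@@H](CC=C(C)C)O[Si](C(C)C)(C(C)C)O/C(=C\OC(C)=O)C(C)=C
F6 | step 5 | C8-epimeric cycloadduct (epimer of 11) | O=C1[C@@H](CC=C(C)C)O[Si](C(C)C)(C(C)C)OC2=C(C)CC[C@@H]1[C@H]2OC(C)=O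
F7 | step 5 | C8-epimeric methylidene cycloadduct (epimer of 12) | C=C1[C@@H](CC=C(C)C)O[Si](C(C)C)(C(C)C)OC2=C(C)CC[C@@H]1[C@H]2OC(C)=O
F8 | step 5 | C8-epimeric acetoxysilyl ether (epimer of 13) | C=C([C@@H](CC=C(C)C)O[Si](OC(C)=O)(C(C)C)C(C)C)[C@@H]1CC=C(C)C(=O)[C@@H]1OC(C)=O
F9 | step 5 | (8R)-hydroxy enone (C8 epimer of 14) | C=C([C@@H](CC=C(C)C)O)[C@@H]1CC=C(C)C(=O)[C@@H]1OC(C)=O
F10 | step 7 | chloro(diisopropyl)silyl ether of the C1-phenylselanyl ketone (C1 epimers) | C=C([C@H](CC=C(C)C)O[Si](Cl)(C(C)C)C(C)C)[C@@H]1CCC(C)([Se]c2ccccc2)C(=O)[C@@H]1OC(C)=O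
F11 | step 7 | C1-phenylselanyl hydroxy ketone (C1 epimers) | C=C([C@H](CC=C(C)C)O)[C@@H]1CCC(C)([Se]c2ccccc2)C(=O)[C@@H]1OC(C)=O
F12 | step 11 | C6 2-[bis(2,2,2-trifluoroethoxy)phosphoryl]propanoate of 18 | C=C([C@H](CC=C(C)C)OC(=O)/C(C)=C\C)[C@@H]1C[C@@H]2O[C@]2(C)[C@H](OC(=O)C(C)P(=O)(OCC(F)(F)F)OCC(F)(F)F)[C@@H]1OC(C)=O
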